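**Retrosynthetic overview**
1. Stipulin is cut at the C(=O)–Cα bond of the enone. The ring A aldehyde (2,4-dihydroxy-5-prenylbenzaldehyde) serves as an acyl anion equivalent through its chelated acyl–rhodium hydride and adds to the ring B terminal alkyne (4-ethynyl-2-prenylphenol). Syn hydroacylation gives the E-enone directly, without protecting groups.
2. Ring B alkyne ⇐ 4-hydroxy-3-prenylbenzaldehyde (one-carbon homologation) ⇐ 4-hydroxybenzaldehyde (ortho C-prenylation).
3. Ring A aldehyde ⇐ 2,4-dihydroxybenzaldehyde (Friedel–Crafts prenylation at C5).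
4. No ring is formed: rings A and B are bought as benzaldehydes, and the only stereo-element (the E alkene) is set in the key step.

Assumption: stipulin has no stereocentre, so "single enantiomer" is read as the single E (trans) isomer drawn.
Assumption: catalyst-bound species of the rhodium cycle are described in words and carry no compound number.

**Step 1**
Reactants: 1 2,4-dihydroxybenzaldehyde
Product: 2 2,4-dihydroxy-5-(3-methylbut-2-en-1-yl)benzaldehyde
Conditions: 2-methylbut-3-en-2-ol (1.2 equiv), BF3·OEt2 (0.5 equiv), 1,4-dioxane, rt, 8 h; chromatography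
Reagents that add atoms: 2-methylbut-3-en-2-ol, C=CC(C)(C)O
Why: Friedel–Crafts prenylation, in which BF3 ionises the tertiary allylic alcohol to the dimethylallyl cation that attacks through its primary terminus at C5 (para to the 2-OH, ortho to the 4-OH, far less crowded than C3 between the two hydroxyls), so the 5-prenyl isomer is the main product and the 3-prenyl and 3,5-diprenyl by-products are removed by chromatography; no stereocentre is formed.

**Step 2**
Reactants: 3 4-hydroxybenzaldehyde
Product: 4 4-hydroxy-3-(3-methylbut-2-en-1-yl)benzaldehyde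
Conditions: 1-bromo-3-methylbut-2-ene (1.0 equiv), 10% aq. KOH (2 equiv), rt, 24 h; then HCl to pH 3; chromatography
Reagents that add atoms: 1-bromo-3-methylbut-2-ene (prenyl bromide), CC(C)=CCBr
Why: Ortho C-alkylation of an ambident phenoxide, where water hydrogen-bonds the phenoxide oxygen so that a useful share of the SN2 alkylation occurs at the ring carbon ortho to the oxygen (para is blocked by CHO) and the dienone re-aromatises, the O-prenyl ether being a separable by-product; no stereocentre is formed.

**Step 3**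
Reactants: 4 4-hydroxy-3-(3-methylbut-2-en-1-yl)benzaldehyde
Product: 6 4-ethynyl-2-(3-methylbut-2-en-1-yl)phenol, via diazoalkene 5 (not isolated)
Conditions: dimethyl (1-diazo-2-oxopropyl)phosphonate (1.5 equiv), K2CO3 (3 equiv), MeOH, 0 °C to rt, 16 h, argon; aq. NH4Cl work-up; product used promptly
Reagents that add atoms: dimethyl (1-diazo-2-oxopropyl)phosphonate, CC(=O)C(=[N+]=[N-])P(=O)(OC)OC
Why: Seyferth–Gilbert homologation in the Ohira–Bestmann variant, in which methanolysis of the reagent gives the dimethyl (diazomethyl)phosphonate anion, its Horner–Wadsworth–Emmons reaction with the aldehyde gives diazoalkene 5, and loss of N2 with a 1,2-hydride shift gives the terminal alkyne under conditions mild enough for the phenoxide and the prenyl group; no stereocentre is formed.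

**Step 4 (key step)**
Reactants: 2 2,4-dihydroxy-5-(3-methylbut-2-en-1-yl)benzaldehyde; 6 4-ethynyl-2-(3-methylbut-2-en-1-yl)phenol
Product: 7 stipulin, (E)-1-[2,4-dihydroxy-5-(3-methylbut-2-en-1-yl)phenyl]-3-[4-hydroxy-3-(3-methylbut-2-en-1-yl)phenyl]prop-2-en-1-one
Conditions: [RhCl(C8H12)]2 (C8H12 = cycloocta-1,5-diene, 2.5 mol %), Fe(C5H4PPh2)2 (dppf, 5 mol %), Na2CO3 (10 mol %), toluene/1,4-dioxane 4:1, 80 °C, argon; 6 (1.3 equiv) added over 2 h
Reagents that add atoms: none
Why: Chelation-assisted rhodium-catalysed intermolecular alkyne hydroacylation, in which the rhodium phenoxide of 2 adds the formyl C–H bond oxidatively at monovalent rhodium to give a five-membered acyl rhodium hydride chelate at trivalent rhodium (the natively electrophilic aldehyde carbon now acting as a metal-bound acyl anion equivalent), syn hydrometallation of the alkyne of 6 puts rhodium on the unhindered terminal carbon, and acyl–alkenyl reductive elimination gives the linear enone with H and acyl added syn, which fixes the E geometry (no stereocentre is created) while the trisubstituted prenyl alkenes and free phenols are spectators.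

**Compound list**
1 | 2,4-dihydroxybenzaldehyde | O=Cc1ccc(O)cc1O | starting material
2 | 2,4-dihydroxy-5-(3-methylbut-2-en-1-yl)benzaldehyde | CC(C)=CCc1cc(C=O)c(O)cc1O | intermediate
3 | 4-hydroxybenzaldehyde | O=Cc1ccc(O)cc1 | starting material
4 | 4-hydroxy-3-(3-methylbut-2-en-1-yl)benzaldehyde | CC(C)=CCc1cc(C=O)ccc1O | intermediate
5 | 4-(2-diazoethenyl)-2-(3-methylbut-2-en-1-yl)phenol (diazoalkene, not isolated) | CC(C)=CCc1cc(C=C=[N+]=[N-])ccc1O | intermediate
6 | 4-ethynyl-2-(3-methylbut-2-en-1-yl)phenol | CC(C)=CCc1cc(C#C)ccc1O | intermediate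
7 | stipulin, (E)-1-[2,4-dihydroxy-5-(3-methylbut-2-en-1-yl)phenyl]-3-[4-hydroxy-3-(3-methylbut-2-en-1-yl)phenyl]prop-2-en-1-one | CC(C)=CCc1cc(/C=C/C(=O)c2cc(CC=C(C)C)c(O)cc2O)ccc1O | target

**Step count**
Total steps: 4. Longest linear sequence: 3 steps (3 → 4 → 6 → 7); step 1 runs in parallel.

**Three steps most likely to fail, with fallbacks**

Step 4 is the riskiest. Alkyne insertion may give some branched 1,1-disubstituted enone, the 2'-hydroxychalcone may close to the flavanone by oxa-Michael addition, the terminal alkyne may dimerise on rhodium, and the free phenols may slow the catalyst. The fallback replaces the catalytic acyl anion equivalent by a stoichiometric one (Corey–Seebach dithiane anion opening an epoxide). It sets out from 2, with 4 as the second component, and comes back to the route at 7.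
- Aldehyde 2 is treated with propane-1,3-dithiol and catalytic BF3·OEt2 (CH2Cl2, 0 °C) to give 4-(1,3-dithian-2-yl)-6-(3-methylbut-2-en-1-yl)benzene-1,3-diol F1.
- Its phenols are capped with MOMCl and i-Pr2NEt to give 2-[2,4-bis(methoxymethoxy)-5-(3-methylbut-2-en-1-yl)phenyl]-1,3-dithiane F2.
- Aldehyde 4 is protected in the same way to 4-(methoxymethoxy)-3-(3-methylbut-2-en-1-yl)benzaldehyde F3.
- Corey–Chaykovsky methylenation (trimethylsulfonium iodide, NaH, DMSO/THF) converts it into racemic 2-[4-(methoxymethoxy)-3-(3-methylbut-2-en-1-yl)phenyl]oxirane F4.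
- Lithiation of the dithiane (n-BuLi, THF, −78 to −30 °C) and SN2 opening of the epoxide at its CH2 carbon give racemic 2-{2-[2,4-bis(methoxymethoxy)-5-(3-methylbut-2-en-1-yl)phenyl]-1,3-dithian-2-yl}-1-[4-(methoxymethoxy)-3-(3-methylbut-2-en-1-yl)phenyl]ethan-1-ol F5.
- MeI and CaCO3 in aqueous MeCN (45 °C) unmask the ketone to give racemic 1-[2,4-bis(methoxymethoxy)-5-(3-methylbut-2-en-1-yl)phenyl]-3-hydroxy-3-[4-(methoxymethoxy)-3-(3-methylbut-2-en-1-yl)phenyl]propan-1-one F6.
- HCl in MeOH (40 °C) removes the three MOM groups and dehydrates the p-hydroxybenzylic alcohol to the thermodynamically favoured E-enone 7; the racemic carbinol centre disappears in this step.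

Step 1 is the second risk: the 5-prenyl isomer must be separated from the 3-prenyl and 3,5-diprenyl products, the yield is modest, and acid can cyclise the ortho-prenylphenol to a chroman. The fallback fixes the position with a halogen and a cross-coupling instead of an electrophilic substitution. It sets out from 1 and comes back at 2.
- Br2 in AcOH (0 °C to rt) brominates 1 para to the 2-OH to give 5-bromo-2,4-dihydroxybenzaldehyde F7.
- Stille coupling with tributyl(3-methylbut-2-en-1-yl)stannane (Pd(PPh3)4 as the zerovalent palladium source, DMF, 95 °C) puts the prenyl group only where the bromine was, giving 2.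

Step 3 is the third risk: the phenoxide of 4 is a poor electrophile towards the phosphonate anion, and the 4-ethynylphenol product is prone to polymerise. The fallback is a Corey–Fuchs sequence on the silyl-protected phenol. It sets out from 4 and comes back at 6.
- TBSCl and imidazole (DMF, rt) give 4-[(tert-butyldimethylsilyl)oxy]-3-(3-methylbut-2-en-1-yl)benzaldehyde F8.
- CBr4 and PPh3 (CH2Cl2, 0 °C) give tert-butyl[4-(2,2-dibromoethenyl)-2-(3-methylbut-2-en-1-yl)phenoxy]dimethylsilane F9.
- n-BuLi (2.2 equiv, THF, −78 °C), then water, gives tert-butyl[4-ethynyl-2-(3-methylbut-2-en-1-yl)phenoxy]dimethylsilane F10 by Fritsch–Buttenberg–Wiechell rearrangement.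
- Tetrabutylammonium fluoride (THF, 0 °C) frees the phenol to give 6.

**Further compounds**
F1 | step 4 | 4-(1,3-dithian-2-yl)-6-(3-methylbut-2-en-1-yl)benzene-1,3-diol | CC(C)=CCc1cc(C2SCCCS2)c(O)cc1O
F2 | step 4 | 2-[2,4-bis(methoxymethoxy)-5-(3-methylbut-2-en-1-yl)phenyl]-1,3-dithiane | COCOc1cc(OCOC)c(CC=C(C)C)cc1C1SCCCS1
F3 | step 4 | 4-(methoxymethoxy)-3-(3-methylbut-2-en-1-yl)benzaldehyde | COCOc1ccc(C=O)cc1CC=C(C)C
F4 | step 4 | 2-[4-(methoxymethoxy)-3-(3-methylbut-2-en-1-yl)phenyl]oxirane (racemic) | COCOc1ccc(C2CO2)cc1CC=C(C)C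
F5 | step 4 | 2-{2-[2,4-bis(methoxymethoxy)-5-(3-methylbut-2-en-1-yl)phenyl]-1,3-dithian-2-yl}-1-[4-(methoxymethoxy)-3-(3-methylbut-2-en-1-yl)phenyl]ethan-1-ol (racemic) | COCOc1cc(OCOC)c(CC=C(C)C)cc1C1(CC(O)c2ccc(OCOC)c(CC=C(C)C)c2)SCCCS1
F6 | step 4 | 1-[2,4-bis(methoxymethoxy)-5-(3-methylbut-2-en-1-yl)phenyl]-3-hydroxy-3-[4-(methoxymethoxy)-3-(3-methylbut-2-en-1-yl)phenyl]propan-1-one (racemic) | COCOc1cc(OCOC)c(CC=C(C)C)cc1C(=O)CC(O)c1ccc(OCOC)c(CC=C(C)C)c1
F7 | step 1 | 5-bromo-2,4-dihydroxybenzaldehyde | O=Cc1cc(Br)c(O)cc1O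
F8 | step 3 | 4-[(tert-butyldimethylsilyl)oxy]-3-(3-methylbut-2-en-1-yl)benzaldehyde | CC(C)=CCc1cc(C=O)ccc1O[Si](C)(C)C(C)(C)C
F9 | step 3 | tert-butyl[4-(2,2-dibromoethenyl)-2-(3-methylbut-2-en-1-yl)phenoxy]dimethylsilane | CC(C)=CCc1cc(C=C(Br)Br)ccc1O[Si](C)(C)C(C)(C)C
F10 | step 3 | tert-butyl[4-ethynyl-2-(3-methylbut-2-en-1-yl)phenoxy]dimethylsilane | CC(C)=CCc1cc(C#C)ccc1O[Si](C)(C)C(C)(C)C
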